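Compound numbers are those of the compound list after the steps. Ring positions are cited in labdane numbering (ring A = C1–C5 and C10, ring B = C5–C10); α is the face opposite the C10 methyl.

## Analysis of the target

Target 23 is a labdane-type diterpenoid. It is a trans-fused decalin with a gem-dimethyl C4, an angular methyl on C10, a methyl on C8 and an acetoxy group on C6. C9 carries a hydroxyl group and the C11–C12 link to C13 of an α-substituted but-2-en-4-olide (C13=C14, C15H2–O, C16=O).

There are five stereocentres, 5S, 6S, 8R, 9R and 10S. H-5 is α and the C10 methyl β (trans fusion). The C6 acetoxy group is α and equatorial, the C8 methyl α and equatorial (H-8 β, axial), and the C9 hydroxyl α and axial with the side chain β. The two oxygens therefore sit 1,4 to each other across ring B on the same face, opposite the axial C10 methyl, with C7 and C8 between them.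

The sensitive groups are the tertiary neopentyl C9 carbinol (ionisation invites dehydration or methyl migration from C10), the secondary acetate and the butenolide (both base- and nucleophile-labile). Once C12 is a carbonyl carbon, the C9 hydroxyl is also β to it and open to retro-aldol loss.

The synthesis is hard for three reasons. C9 is fully substituted and wedged between quaternary C10 and tertiary C8, so a carbonyl addition there is slow and its face uncertain. The C6 oxygen must be equatorial, which is the epimer hydride reagents do not deliver from a C6 ketone. The C8 methyl must end up equatorial next to C9.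

The plan rests on the cis-1,4 arrangement of O–C6 and O–C9 on ring B. This is what remains when a peroxide bridge laid across C6 and C9 of a C6=C7/C8=C9 diene is opened. Both C–O bonds can therefore come from dioxygen 14 in one step, and the C9 carbinol needs neither a cation nor a carbonyl addition.

## Retrosynthetic reasoning

**Butenolide.** In 23 the C13=C14 double bond is moved back to the exocyclic C12=C13 position (22), and that bond is cut to aldehyde 20 and the lactone ylide 21. An endocyclic α-substituted butenolide has no direct olefination equivalent, whereas its exocyclic isomer is what a stabilised ylide gives under neutral conditions. The acetate and the β-hydroxy aldehyde of 20 tolerate those conditions. The whole lactone then arrives as one C4 unit in the last two steps. The forward reactions must give an E-selective olefination and a thermodynamically driven shift of the double bond into the ring.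

**Aldehyde and acetate.** 20 is traced to acetal 19 and this to diol 18. C12 is carried as a dioxolane from the moment C11–C12 are introduced and is unmasked only when the ylide is ready to consume it. The acetate is placed at 18, where the secondary equatorial C6 hydroxyl and the tertiary C9 hydroxyl differ enough for selective acylation.

**Ring B reduction.** The C8–H and C6–H bonds of 18 are removed to give enone 16 (through ketone 17). The forward dissolving-metal reduction has to deliver hydrogen to C8 axially from the β face and then convert the C6 ketone into the equatorial alcohol. 16 is the base-induced isomer of peroxide 15; the O–O bond breaks toward C6 because only C6 carries a hydrogen. The detour through the C6 ketone is accepted because it turns the unreactive C7=C8 alkene into an enone and lets C6 be set under thermodynamic control.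

**Key disconnection.** Both C–O bonds of 15 are cut in one retro-(4+2) step to diene 13 and dioxygen 14. Cutting here removes the C9 carbinol problem altogether: the tertiary C–O bond is made by a concerted cycloaddition on a flat diene whose faces are differentiated by the C10 methyl. The forward reaction must add the oxygen bridge on the α face and must outrun ene-type oxygenation.

**Diene and C9 chain.** 13 is traced to sulfone 12 by restoring a C2–S bond. 12 is cut at C9–C11 into dienyl triflate 10 and the acetal Grignard reagent 11, and 10 is the enol derivative of enone 8. The tetrasubstituted diene carbon C9 is thus the former carbonyl carbon. Because C10 is quaternary, 8 can enolise only through the γ-carbon C6, which gives exactly the C6=C7/C8=C9 diene. The sulfone is removed at 12 and not at 8, because reductive desulfonylation of 8 would also reduce its enone; 12 holds only an unactivated diene and an acetal.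

**Ring A.** The C3–C4 bond of 8 is cut to the monocyclic enone 7. In the forward sense a tertiary radical generated at C4 from the isopropenyl group adds to the vinyl sulfone terminus. This closes ring A and creates the gem-dimethyl quaternary carbon in one step, with no functional handle beyond what 7 already has. The sulfonyl group is there only to direct the closure to the six-membered ring.

**Carvone alkylations.** The C10–C1 and C10–methyl bonds of 7 are cut to 4 and allyl bromide 5, and then to (R)-carvone 1 and iodomethane 2. Carvone supplies the C5 configuration, the C8 methyl, the C7=C8 alkene and the C9 carbonyl. The methyl is introduced first and the larger chain second, so that the chain enters anti to the isopropenyl group, which is the relationship a trans ring fusion requires.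

## Alternatives that were turned down

**Alternative 1:** Ring A is disconnected at C10–C1 and C4–C5. Forward, 2,6-dimethyl-1,4-benzoquinone A1 and 4-methylpenta-1,3-diene A2 combine in a Diels–Alder reaction under a chiral boron Lewis acid, and the cis adduct is epimerised at C5 to the trans-fused enedione A3.
- For it: two achiral commodity compounds and catalytic enantiocontrol give, in one flask, a bicycle that already has C10, the gem-dimethyl C4, oxygen on both C6 and C9 and the C7=C8 alkene with its methyl. The chosen route reaches that oxidation pattern only at 16. On step count to the ring system and on independence from the chiral pool, this alternative is stronger.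
- Against it: A2 carries a cis methyl on its diene terminus, which disfavours the s-cis conformer and makes it a sluggish, acid-sensitive diene. More seriously, the hard problem is only postponed. The C11–C12 chain would have to be added to the C9 carbonyl of A3, the more hindered of two conjugated carbonyls, and on the β face next to the angular methyl. Neither the site nor the face is secured by anything in A3. The C2=C3 alkene must also be saturated beside the enedione.
- Comparison: the chosen strategy is longer to the ring system, but it forms the C9–O bond with the chain already in place and with the face dictated by the C10 methyl.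

**Alternative 2:** The C9–C10 bond is disconnected. Forward, the δ-lactone A4, O-silylated at its enolate stage, undergoes an Ireland–Claisen rearrangement through a boat transition state to the ring B cyclohexene acid A5.
- For it: the two adjacent fully substituted carbons C9 and C10 are joined in one sigmatropic event with chirality transfer. The C9 chain and the C8 methyl are already in place. The C5=C6 alkene of A5 could take up H-5 and the C6 oxygen by a syn hydroboration on the α face, which is a more direct way to the 6α oxygen than the ketone detour of the chosen route. On these two points it is as strong or stronger.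
- Against it: C9 of A5 carries a carboxyl group where 23 needs a hydroxyl. Exchanging carbon for oxygen with retention at a quaternary neopentyl centre costs several steps and passes through a radical or cation at C9. The rearrangement has to bond a tetrasubstituted ketene acetal carbon to a tetrasubstituted alkene carbon. A4 needs its own enantioselective synthesis with two relevant stereocentres.
- Comparison: the chosen strategy puts the correct heteroatom on C9 directly and draws its absolute configuration from 1.

**Alternative 3:** C8 is inserted between C7 and C9. Forward, diazoethane A7 adds to the ketone of the hydrindenone A6 under a Lewis acid, and the C7 methylene migrates with loss of dinitrogen to give the octalenone A8.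
- For it: A6 descends in few steps from an amino-acid-catalysed annulation, so either enantiomer is accessible catalytically. The C8 methyl of A8 is α to the ketone and can be equilibrated to the equatorial epimer. That is thermodynamic control where the chosen route relies on a kinetic protonation, and on this point the alternative is stronger.
- Against it: migration of the C7 methylene must beat migration of quaternary C10, epoxide formation and double homologation, and A7 is a hazardous reagent that cannot be stored. After the key step the side chain still has to be added to the C9 ketone of A8, between quaternary C10 and an enolisable C8, with equatorial entry on the β face.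
- Comparison: the chosen strategy avoids that addition; in return it accepts a longer sequence and sets C8 by axial protonation of an enone.

Key step: step 7

Remark on the chemistry: 11 (as its THF solution) and 21 are taken as purchased reagents. The sulfone-bearing carbon (labdane C2) in 8, 9, 10 and 12 is an epimer mixture that converges in step 6.

## Route

Step 1
Reactants: 1 (R)-carvone; 2 iodomethane
Product: 4 (5R,6S)-2,6-dimethyl-5-(prop-1-en-2-yl)cyclohex-2-en-1-one (formed together with its 6R epimer), via lithium dienolate 3 (not isolated)
Conditions: LiN(iPr)2 (1.05 equiv), THF, –78 °C; MeI, –78 → 0 °C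
Reagents that add atoms: iodomethane 2, CI
Why: Kinetic deprotonation at the α′ carbon gives the cross-conjugated lithium dienolate, which is C-methylated (enolate alkylation). The new centre forms as an epimer mixture, mainly methyl trans to the isopropenyl group, which is of no consequence because it is planarised again in step 2.

Step 2
Reactants: 4 (5R,6S)-2,6-dimethyl-5-(prop-1-en-2-yl)cyclohex-2-en-1-one; 5 [(3-bromoprop-1-en-2-yl)sulfonyl]benzene
Product: 7 (5S,6S)-2,6-dimethyl-6-[2-(phenylsulfonyl)prop-2-en-1-yl]-5-(prop-1-en-2-yl)cyclohex-2-en-1-one, via lithium dienolate 6 (not isolated)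
Conditions: LiN(iPr)2 (1.1 equiv), THF, –78 → 0 °C; enolate added to 5 (1.3 equiv), THF, –78 → –20 °C
Reagents that add atoms: [(3-bromoprop-1-en-2-yl)sulfonyl]benzene 5, C=C(CBr)S(=O)(=O)c1ccccc1
Why: Deprotonation at the only α′ hydrogen gives a tetrasubstituted enolate that is allylated by the highly reactive bromide; direct displacement and conjugate addition–bromide elimination lead to the same product. The electrophile should enter anti to the neighbouring isopropenyl group, so the chain ends up trans and the methyl cis to it; this sets C10. Inverse addition keeps the enolate from adding to the vinyl sulfone of the product.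

Step 3
Reactants: 7 (5S,6S)-2,6-dimethyl-6-[2-(phenylsulfonyl)prop-2-en-1-yl]-5-(prop-1-en-2-yl)cyclohex-2-en-1-one
Product: 8 (4aS,8aS)-2,5,5,8a-tetramethyl-7-(phenylsulfonyl)-4a,5,6,7,8,8a-hexahydronaphthalen-1(4H)-one (epimers at the sulfone carbon)
Conditions: Fe(acac)3 (30 mol%), PhSiH3 (2.5 equiv), EtOH/(CH2OH)2 5:1, 60 °C
Reagents that add atoms: none
Why: An iron hydride transfers a hydrogen atom to the CH2 terminus of the electron-rich isopropenyl group (metal-hydride hydrogen atom transfer), and the tertiary C4 radical adds to the unsubstituted terminus of the vinyl sulfone in a 6-endo Giese cyclisation, because the sulfonyl group stabilises the radical on the internal carbon. The α-sulfonyl radical is then reduced by divalent iron and protonated by the solvent. The trans ring fusion follows from the trans placement of the two reacting arms on ring B; the new centre at C2 is uncontrolled and is removed in step 6.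

Step 4
Reactants: 8 (4aS,8aS)-2,5,5,8a-tetramethyl-7-(phenylsulfonyl)-4a,5,6,7,8,8a-hexahydronaphthalen-1(4H)-one
Product: 10 (4aS,8aS)-2,5,5,8a-tetramethyl-7-(phenylsulfonyl)-4a,5,6,7,8,8a-hexahydronaphthalen-1-yl trifluoromethanesulfonate, via potassium dienolate 9 (not isolated)
Conditions: KN(SiMe3)2 (1.2 equiv), THF, –78 → –20 °C; PhNTf2 (1.3 equiv), –78 °C → rt
Reagents that add atoms: N-phenylbis(trifluoromethanesulfonimide), O=S(=O)(N(c1ccccc1)S(=O)(=O)C(F)(F)F)C(F)(F)F
Why: C10 is quaternary, so the enone can enolise only through the γ-carbon C6; the extended dienolate is O-sulfonylated to give the C6=C7/C8=C9 dienyl triflate (enol triflate formation). The silylamide base should not metallate the much less acidic α-sulfonyl C–H.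

Step 5
Reactants: 10 (4aS,8aS)-2,5,5,8a-tetramethyl-7-(phenylsulfonyl)-4a,5,6,7,8,8a-hexahydronaphthalen-1-yl trifluoromethanesulfonate; 11 (1,3-dioxolan-2-ylmethyl)magnesium bromide
Product: 12 2-{[(4aS,8aS)-2,5,5,8a-tetramethyl-7-(phenylsulfonyl)-4a,5,6,7,8,8a-hexahydronaphthalen-1-yl]methyl}-1,3-dioxolane
Conditions: Fe(acac)3 (10 mol%), 11 (2.0 equiv, 0.5 M in THF), THF/NMP, –30 → 0 °C
Reagents that add atoms: (1,3-dioxolan-2-ylmethyl)magnesium bromide 11, Br[Mg]CC1OCCO1
Why: Iron-catalysed Kumada coupling of alkenyl triflates with primary alkyl Grignard reagents is fast below 0 °C, which should outrun β-alkoxide elimination of the reagent and metallation next to the sulfone. Diene, sulfone and acetal are spectators and no stereocentre is formed.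

Step 6
Reactants: 12 2-{[(4aS,8aS)-2,5,5,8a-tetramethyl-7-(phenylsulfonyl)-4a,5,6,7,8,8a-hexahydronaphthalen-1-yl]methyl}-1,3-dioxolane
Product: 13 2-{[(4aS,8aS)-2,5,5,8a-tetramethyl-4a,5,6,7,8,8a-hexahydronaphthalen-1-yl]methyl}-1,3-dioxolane
Conditions: Na(Hg) (6% Na, excess), Na2HPO4, MeOH/THF, –20 °C → rt
Reagents that add atoms: none
Why: Electron transfer to the aryl sulfone cleaves the C2–S bond and methanol protonates the carbon (reductive desulfonylation). An unactivated conjugated diene and a dioxolane are not reduced under these buffered conditions, and both C2 epimers converge to one compound.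

Step 7
Reactants: 13 2-{[(4aS,8aS)-2,5,5,8a-tetramethyl-4a,5,6,7,8,8a-hexahydronaphthalen-1-yl]methyl}-1,3-dioxolane; 14 dioxygen
Product: 15 2-{[(1R,4S,4aS,8aS)-2,5,5,8a-tetramethyl-4a,5,6,7,8,8a-hexahydro-1,4-epidioxynaphthalen-1(4H)-yl]methyl}-1,3-dioxolane (6α,9α-epidioxide)
Conditions: O2 (1 atm), 5,10,15,20-tetraphenylporphyrin (1 mol%), CH2Cl2, white LED light, –40 °C
Reagents that add atoms: dioxygen 14, O=O
Why: The excited sensitiser passes its energy to 14, and singlet dioxygen adds across C6 and C9 of the homoannular diene in a concerted suprafacial (4+2) cycloaddition, forming both C–O bonds without charged or radical intermediates. The closest known reaction type is the dye-sensitised photooxygenation of ring B dienes of steroids and of simple cyclohexa-1,3-dienes to 1,4-epidioxides. No carbocycle is formed; the six-membered 1,2-dioxine ring bridging ring B (a 2,3-dioxabicyclo[2.2.2]oct-5-ene) closes by cycloaddition, both oxygens bonding to the same face of the diene. C6 and C9 are both set by the face of approach: the pseudoaxial C10 methyl next to C9 and the axial 4β-methyl above C6 shield the β face, whereas the α face carries only H-5 and the axial H-1, so the bridge should form on the α face, and the bridge itself enforces the cis relationship of the two oxygens. The step needs cycloaddition to win over ene-type oxygenation at the tetrasubstituted C8=C9 bond (allylic hydrogens on the C8 methyl and C11); the diene is locked s-cis in a six-membered ring, the situation in which cycloaddition is normally the faster path, and low temperature in an aprotic solvent supports it. The acetal is inert to singlet dioxygen, and the peroxide is kept cold and taken on directly.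

Step 8
Reactants: 15 2-{[(1R,4S,4aS,8aS)-2,5,5,8a-tetramethyl-4a,5,6,7,8,8a-hexahydro-1,4-epidioxynaphthalen-1(4H)-yl]methyl}-1,3-dioxolane
Product: 16 (4R,4aS,8aS)-4-(1,3-dioxolan-2-ylmethyl)-4-hydroxy-3,4a,8,8-tetramethyl-4a,5,6,7,8,8a-hexahydronaphthalen-1(4H)-one
Conditions: DBU (0.2 equiv), CH2Cl2, 0 °C → rt
Reagents that add atoms: none
Why: Kornblum–DeLaMare rearrangement: the base removes H-6, the only hydrogen on a peroxide-bearing carbon, and the O–O bond breaks to give the C6 ketone conjugated with C7=C8 and the C9 alcohol. C9 keeps its configuration; the C6 centre is given up here and set again in step 9.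

Step 9
Reactants: 16 (4R,4aS,8aS)-4-(1,3-dioxolan-2-ylmethyl)-4-hydroxy-3,4a,8,8-tetramethyl-4a,5,6,7,8,8a-hexahydronaphthalen-1(4H)-one
Product: 18 (1R,2R,4S,4aS,8aS)-1-(1,3-dioxolan-2-ylmethyl)-2,5,5,8a-tetramethyldecahydronaphthalene-1,4-diol, via saturated hydroxy ketone 17 (not isolated)
Conditions: Li (12 equiv), NH3(l)/THF, –78 °C; EtOH added slowly, –78 → –33 °C; NH4Cl
Reagents that add atoms: none
Why: Dissolving-metal enone reduction: the radical anion is protonated at the β-carbon C8 along the axis of the π system, that is pseudoaxially from the β face, which leaves the methyl equatorial (8α) and avoids a syn-diaxial clash with the C10 methyl. Ethanol then protonates the enolate, and ketone 17 is reduced under thermodynamic control to the equatorial 6α-alcohol, since the axial epimer would be syn-diaxial to the C10 and 4β methyls. The C9 hydroxyl is present as its lithium alkoxide, a poor leaving group, and the dioxolane is inert.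

Step 10
Reactants: 18 (1R,2R,4S,4aS,8aS)-1-(1,3-dioxolan-2-ylmethyl)-2,5,5,8a-tetramethyldecahydronaphthalene-1,4-diol
Product: 19 (1S,3R,4R,4aS,8aS)-4-(1,3-dioxolan-2-ylmethyl)-4-hydroxy-3,4a,8,8-tetramethyldecahydronaphthalen-1-yl acetate
Conditions: Ac2O (1.5 equiv), pyridine, DMAP (10 mol%), CH2Cl2, rt
Reagents that add atoms: acetic anhydride, CC(=O)OC(C)=O
Why: Nucleophile-catalysed acylation distinguishes the secondary equatorial C6 hydroxyl from the tertiary neopentyl C9 hydroxyl, which should not react at room temperature (selective esterification).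

Step 11
Reactants: 19 (1S,3R,4R,4aS,8aS)-4-(1,3-dioxolan-2-ylmethyl)-4-hydroxy-3,4a,8,8-tetramethyldecahydronaphthalen-1-yl acetate
Product: 20 (1S,3R,4R,4aS,8aS)-4-hydroxy-3,4a,8,8-tetramethyl-4-(2-oxoethyl)decahydronaphthalen-1-yl acetate
Conditions: 1 M HCl (aq)/THF 1:4, 0 °C → rt
Reagents that add atoms: water, O
Why: Acid-catalysed acetal hydrolysis; dilute acid at or below room temperature should leave the acetate and the hindered tertiary alcohol untouched. The β-hydroxy aldehyde is used at once so that dehydration and retro-aldol cleavage have no time to set in.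

Step 12
Reactants: 20 (1S,3R,4R,4aS,8aS)-4-hydroxy-3,4a,8,8-tetramethyl-4-(2-oxoethyl)decahydronaphthalen-1-yl acetate; 21 3-(triphenyl-λ5-phosphanylidene)oxolan-2-one
Product: 22 (1S,3R,4R,4aS,8aS)-4-hydroxy-3,4a,8,8-tetramethyl-4-[(2E)-2-(2-oxooxolan-3-ylidene)ethyl]decahydronaphthalen-1-yl acetate
Conditions: 21 (1.5 equiv), toluene, 60 °C
Reagents that add atoms: 3-(triphenyl-λ5-phosphanylidene)oxolan-2-one 21, O=C1OCCC1=P(c1ccccc1)(c1ccccc1)c1ccccc1
Why: Wittig olefination with a lactone-stabilised ylide runs without added base, tolerates the free tertiary alcohol and the acetate, and should give the E-alkylidene lactone, as stabilised ylides do.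

Step 13
Reactants: 22 (1S,3R,4R,4aS,8aS)-4-hydroxy-3,4a,8,8-tetramethyl-4-[(2E)-2-(2-oxooxolan-3-ylidene)ethyl]decahydronaphthalen-1-yl acetate
Product: 23 (1S,3R,4R,4aS,8aS)-4-hydroxy-3,4a,8,8-tetramethyl-4-[2-(2-oxo-2,5-dihydrofuran-3-yl)ethyl]decahydronaphthalen-1-yl acetate
Conditions: RhCl3·3H2O (10 mol%), EtOH, 75 °C
Reagents that add atoms: none
Why: A rhodium hydride formed in ethanol adds to the exocyclic alkene and eliminates toward C14 (alkene isomerisation by hydrometallation and β-hydride elimination), which moves the double bond into the ring to give the more stable endocyclic butenolide. No stereocentre is touched.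

## Compound list

1 | (R)-carvone, (5R)-2-methyl-5-(prop-1-en-2-yl)cyclohex-2-en-1-one | CC1=CC[C@@H](C(C)=C)CC1=O | starting material
2 | iodomethane | CI | starting material
3 | lithium (3R)-6-methyl-3-(prop-1-en-2-yl)cyclohexa-1,5-dien-1-olate (not isolated) | CC1=CC[C@@H](C(C)=C)C=C1O[Li] | intermediate
4 | (5R,6S)-2,6-dimethyl-5-(prop-1-en-2-yl)cyclohex-2-en-1-one (major trans epimer drawn; the 6R epimer accompanies it) | CC1=CC[C@@H](C(C)=C)[C@H](C)C1=O | intermediate
5 | [(3-bromoprop-1-en-2-yl)sulfonyl]benzene | C=C(CBr)S(=O)(=O)c1ccccc1 | starting material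
6 | lithium (3S)-2,6-dimethyl-3-(prop-1-en-2-yl)cyclohexa-1,5-dien-1-olate (not isolated) | CC1=CC[C@@H](C(C)=C)C(C)=C1O[Li] | intermediate
7 | (5S,6S)-2,6-dimethyl-6-[2-(phenylsulfonyl)prop-2-en-1-yl]-5-(prop-1-en-2-yl)cyclohex-2-en-1-one | CC1=CC[C@@H](C(C)=C)[C@](C)(CC(=C)S(=O)(=O)c2ccccc2)C1=O | intermediate
8 | (4aS,8aS)-2,5,5,8a-tetramethyl-7-(phenylsulfonyl)-4a,5,6,7,8,8a-hexahydronaphthalen-1(4H)-one (epimers at C7 of this name, labdane C2) | CC1=CC[C@H]2C(C)(C)CC(S(=O)(=O)c3ccccc3)C[C@]2(C)C1=O | intermediate
9 | potassium (4aS,8aS)-2,5,5,8a-tetramethyl-7-(phenylsulfonyl)-4a,5,6,7,8,8a-hexahydronaphthalen-1-olate (not isolated) | C1=CC(C)=C(O[K])[C@@]2(C)CC(S(=O)(=O)c3ccccc3)CC(C)(C)[C@H]12 | intermediate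
10 | (4aS,8aS)-2,5,5,8a-tetramethyl-7-(phenylsulfonyl)-4a,5,6,7,8,8a-hexahydronaphthalen-1-yl trifluoromethanesulfonate | C1=CC(C)=C(OS(=O)(=O)C(F)(F)F)[C@@]2(C)CC(S(=O)(=O)c3ccccc3)CC(C)(C)[C@H]12 | intermediate
11 | (1,3-dioxolan-2-ylmethyl)magnesium bromide | Br[Mg]CC1OCCO1 | starting material
12 | 2-{[(4aS,8aS)-2,5,5,8a-tetramethyl-7-(phenylsulfonyl)-4a,5,6,7,8,8a-hexahydronaphthalen-1-yl]methyl}-1,3-dioxolane | C1=CC(C)=C(CC3OCCO3)[C@@]2(C)CC(S(=O)(=O)c3ccccc3)CC(C)(C)[C@H]12 | intermediate
13 | 2-{[(4aS,8aS)-2,5,5,8a-tetramethyl-4a,5,6,7,8,8a-hexahydronaphthalen-1-yl]methyl}-1,3-dioxolane | C1=CC(C)=C(CC2OCCO2)[C@@]2(C)CCCC(C)(C)[C@H]12 | intermediate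
14 | dioxygen | O=O | starting material
15 | 2-{[(1R,4S,4aS,8aS)-2,5,5,8a-tetramethyl-4a,5,6,7,8,8a-hexahydro-1,4-epidioxynaphthalen-1(4H)-yl]methyl}-1,3-dioxolane | O1O[C@H]2C=C(C)[C@]1(CC3OCCO3)[C@@]3(C)CCCC(C)(C)[C@H]23 | intermediate
16 | (4R,4aS,8aS)-4-(1,3-dioxolan-2-ylmethyl)-4-hydroxy-3,4a,8,8-tetramethyl-4a,5,6,7,8,8a-hexahydronaphthalen-1(4H)-one | O=C1C=C(C)[C@](O)(CC2OCCO2)[C@@]2(C)CCCC(C)(C)[C@H]12 | intermediate
17 | (3R,4R,4aS,8aS)-4-(1,3-dioxolan-2-ylmethyl)-4-hydroxy-3,4a,8,8-tetramethyloctahydronaphthalen-1(2H)-one (not isolated) | O=C1C[C@@H](C)[C@](O)(CC2OCCO2)[C@@]2(C)CCCC(C)(C)[C@H]12 | intermediate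
18 | (1R,2R,4S,4aS,8aS)-1-(1,3-dioxolan-2-ylmethyl)-2,5,5,8a-tetramethyldecahydronaphthalene-1,4-diol | O[C@H]1C[C@@H](C)[C@](O)(CC2OCCO2)[C@@]2(C)CCCC(C)(C)[C@H]12 | intermediate
19 | (1S,3R,4R,4aS,8aS)-4-(1,3-dioxolan-2-ylmethyl)-4-hydroxy-3,4a,8,8-tetramethyldecahydronaphthalen-1-yl acetate | CC(=O)O[C@H]1C[C@@H](C)[C@](O)(CC2OCCO2)[C@@]2(C)CCCC(C)(C)[C@H]12 | intermediate
20 | (1S,3R,4R,4aS,8aS)-4-hydroxy-3,4a,8,8-tetramethyl-4-(2-oxoethyl)decahydronaphthalen-1-yl acetate | CC(=O)O[C@H]1C[C@@H](C)[C@](O)(CC=O)[C@@]2(C)CCCC(C)(C)[C@H]12 | intermediate
21 | 3-(triphenyl-λ5-phosphanylidene)oxolan-2-one | O=C1OCCC1=P(c1ccccc1)(c1ccccc1)c1ccccc1 | starting material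
22 | (1S,3R,4R,4aS,8aS)-4-hydroxy-3,4a,8,8-tetramethyl-4-[(2E)-2-(2-oxooxolan-3-ylidene)ethyl]decahydronaphthalen-1-yl acetate | CC(=O)O[C@H]1C[C@@H](C)[C@](O)(C/C=C2\CCOC2=O)[C@@]2(C)CCCC(C)(C)[C@H]12 | intermediate
23 | (1S,3R,4R,4aS,8aS)-4-hydroxy-3,4a,8,8-tetramethyl-4-[2-(2-oxo-2,5-dihydrofuran-3-yl)ethyl]decahydronaphthalen-1-yl acetate | CC(=O)O[C@H]1C[C@@H](C)[C@](O)(CCC2=CCOC2=O)[C@@]2(C)CCCC(C)(C)[C@H]12 | target

## Step count and least certain steps

Total step count: 13. Longest linear sequence: 13 steps, from 1 to 23.

Origin of the stereocentres: C5 comes from 1, C10 from step 2, C9 from step 7, and C8 and the final C6 from step 9. Nothing after step 9 touches them.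

**Step 7 (key step).** Three processes could spoil it: ene-type oxygenation at the tetrasubstituted C8=C9 bond competing with cycloaddition, partial approach of dioxygen from the β face, and thermal rearrangement of the tertiary peroxide before it is opened. The fallback sets out from 13 and returns at 19.
- A buffered peracid epoxidation (mCPBA, NaHCO3, CH2Cl2, –20 °C) of the more electron-rich tetrasubstituted alkene on the α face would give the 8α,9α-epoxy-6-ene F1.
- Opening with acetic acid under zerovalent palladium catalysis (Pd(PPh3)4, THF, Tsuji–Trost type) ionises the allylic C8–O bond anti and delivers acetate to C6 anti to the metal. This should give the cis-6α-acetoxy-9α-hydroxy-7-ene F2.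
- Hydrogen-atom-transfer hydrogenation of C7=C8 (Mn(dpm)3, dpm = 2,2,6,6-tetramethylheptane-3,5-dionate, with PhSiH3 and t-BuOOH in i-PrOH) should place the C8 methyl equatorial and give 19.

**Step 3.** The tertiary radical may be reduced before it cyclises, may close in the 5-exo mode, or the hydride may react with the enone. The fallback sets out from 7 and returns at 8. Markovnikov addition of HBr (HBr in AcOH, 0 °C) to the isopropenyl group would give the tertiary bromide (5R,6S)-5-(2-bromopropan-2-yl)-2,6-dimethyl-6-[2-(phenylsulfonyl)prop-2-en-1-yl]cyclohex-2-en-1-one F3. Slow addition of Bu3SnH with AIBN in benzene at 80 °C generates the same C4 radical at low hydride concentration and should close ring A to 8.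

**Step 5.** Oxidative addition and transmetalation may be slow at a tetrasubstituted triflate next to quaternary C10, the Grignard reagent may lose alkoxide by β-elimination, or it may attack the triflate sulfur. The fallback sets out from 10 and returns at 20; it replaces the acetal by an allyl group that is cleaved at the end.
- Stille coupling with allyltributylstannane (Pd(PPh3)4, LiCl, THF, 65 °C) would give the 9-allyl-6,8-diene sulfone F4.
- Na(Hg) in buffered MeOH would give the 9-allyl-6,8-diene F5.
- The operations of steps 7 to 10 would then give, in turn, the 9β-allyl-6α,9α-epidioxide F6, the 9β-allyl-9α-hydroxy-7-en-6-one F7, the 9β-allyl-8α-methyl-6α,9α-diol F8 and its 6α-acetate F9.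
- Ozonolysis of the terminal alkene (O3, CH2Cl2/MeOH, –78 °C; PPh3) gives 20.

**Step 9.** The C9 oxygen may be lost reductively, because the axial C9–O bond is aligned with the enone π system. C8 may also be protonated from the α face, or the ketone reduction may stop halfway. The fallback sets out from 15 and returns at 18. Thiourea in MeOH reduces only the O–O bond and would give the 7-ene-6α,9α-diol F10, which keeps the C6 configuration of the cycloaddition. The hydrogen-atom-transfer hydrogenation described for the key-step fallback then saturates C7=C8 with the methyl equatorial.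

**Step 13.** HCl released from the rhodium salt in hot ethanol may dehydrate the tertiary C9 alcohol, and migration of the double bond may stop short of completion. The fallback sets out from 20 and returns at 23 without passing through 22.
- NaBH4 in MeOH at 0 °C would give the primary alcohol F11.
- I2, PPh3 and imidazole in CH2Cl2 would give the primary iodide F12.
- A nickel-catalysed reductive cross-electrophile coupling with 3-bromofuran-2(5H)-one (NiBr2(dme), 4,4′-di-tert-butyl-2,2′-bipyridine, Zn, DMA) joins C12 to C13 with the butenolide double bond already in place.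

## Further compounds

F1 | step 7 | 8α,9α-epoxy-6-ene: 2-{[8α,9α-epoxy-4,4,8,10-tetramethyl-trans-decal-6-en-9-yl]methyl}-1,3-dioxolane (5α-H, 10β-methyl) | C1=C[C@@]2(C)O[C@@]2(CC3OCCO3)[C@@]3(C)CCCC(C)(C)[C@H]13
F2 | step 7 | 6α-acetoxy-9α-hydroxy-7-ene: 9β-(1,3-dioxolan-2-ylmethyl)-9α-hydroxy-4,4,8,10-tetramethyl-trans-decal-7-en-6α-yl acetate | CC(=O)O[C@H]1C=C(C)[C@](O)(CC2OCCO2)[C@@]2(C)CCCC(C)(C)[C@H]12
F3 | step 3 | (5R,6S)-5-(2-bromopropan-2-yl)-2,6-dimethyl-6-[2-(phenylsulfonyl)prop-2-en-1-yl]cyclohex-2-en-1-one | CC1=CC[C@@H](C(C)(C)Br)[C@](C)(CC(=C)S(=O)(=O)c2ccccc2)C1=O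
F4 | step 5 | 9-allyl-4,4,8,10-tetramethyl-2-(phenylsulfonyl)-trans-decala-6,8-diene (5α-H, 10β-methyl, C2 epimers) | C1=CC(C)=C(CC=C)[C@@]2(C)CC(S(=O)(=O)c3ccccc3)CC(C)(C)[C@H]12
F5 | step 5 | 9-allyl-4,4,8,10-tetramethyl-trans-decala-6,8-diene (5α-H, 10β-methyl) | C1=CC(C)=C(CC=C)[C@@]2(C)CCCC(C)(C)[C@H]12
F6 | step 5 | 9β-allyl-6α,9α-epidioxy-4,4,8,10-tetramethyl-trans-decal-7-ene | O1O[C@H]2C=C(C)[C@]1(CC=C)[C@@]3(C)CCCC(C)(C)[C@H]23
F7 | step 5 | 9β-allyl-9α-hydroxy-4,4,8,10-tetramethyl-trans-decal-7-en-6-one | O=C1C=C(C)[C@](O)(CC=C)[C@@]2(C)CCCC(C)(C)[C@H]12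
F8 | step 5 | 9β-allyl-4,4,8α,10-tetramethyl-trans-decalin-6α,9α-diol | O[C@H]1C[C@@H](C)[C@](O)(CC=C)[C@@]2(C)CCCC(C)(C)[C@H]12
F9 | step 5 | 9β-allyl-9α-hydroxy-4,4,8α,10-tetramethyl-trans-decalin-6α-yl acetate | CC(=O)O[C@H]1C[C@@H](C)[C@](O)(CC=C)[C@@]2(C)CCCC(C)(C)[C@H]12
F10 | step 9 | 9β-(1,3-dioxolan-2-ylmethyl)-4,4,8,10-tetramethyl-trans-decal-7-ene-6α,9α-diol | O[C@H]1C=C(C)[C@](O)(CC2OCCO2)[C@@]2(C)CCCC(C)(C)[C@H]12
F11 | step 13 | (1S,3R,4R,4aS,8aS)-4-hydroxy-4-(2-hydroxyethyl)-3,4a,8,8-tetramethyldecahydronaphthalen-1-yl acetate | CC(=O)O[C@H]1C[C@@H](C)[C@](O)(CCO)[C@@]2(C)CCCC(C)(C)[C@H]12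
F12 | step 13 | (1S,3R,4R,4aS,8aS)-4-hydroxy-4-(2-iodoethyl)-3,4a,8,8-tetramethyldecahydronaphthalen-1-yl acetate | CC(=O)O[C@H]1C[C@@H](C)[C@](O)(CCI)[C@@]2(C)CCCC(C)(C)[C@H]12
A1 | alternative 1 | 2,6-dimethyl-1,4-benzoquinone | CC1=CC(=O)C=C(C)C1=O
A2 | alternative 1 | 4-methylpenta-1,3-diene | C=CC=C(C)C
A3 | alternative 1 | trans-fused 4,4,8,10-tetramethyl-octalin-6,9-dione with alkenes at C2–C3 and C7–C8 (5α-H, 10β-methyl) | O=C1C=C(C)C(=O)[C@@]2(C)CC=CC(C)(C)[C@H]12
A4 | alternative 2 | 3-[2-(benzyloxy)ethyl]-4-methyl-6-(2,6,6-trimethylcyclohex-1-en-1-yl)oxan-2-one, 4-methyl trans to the 6-substituent, C3 epimers | O=C1O[C@H](C2=C(C)CCCC2(C)C)C[C@@H](C)C1CCOCc1ccccc1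
A5 | alternative 2 | 9β-[2-(benzyloxy)ethyl]-4,4,8α,10β-tetramethyl-octal-5-ene-9α-carboxylic acid | C1C=C2C(C)(C)CCC[C@]2(C)[C@@](C(=O)O)(CCOCc3ccccc3)[C@@H]1C
A6 | alternative 3 | 4,4,7a-trimethyl-2,4,5,6,7,7a-hexahydro-1H-inden-1-one (single enantiomer, angular methyl as at C10 of 23) | O=C1CC=C2C(C)(C)CCC[C@]12C
A7 | alternative 3 | diazoethane | CC=[N+]=[N-]
A8 | alternative 3 | 4,4,8α,10β-tetramethyl-octal-5-en-9-one | C[C@@H]1CC=C2C(C)(C)CCC[C@]2(C)C1=O
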